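The route rests on cutting the 2,2-dimethyl-2H-pyran ring (O1, C2, C3, C4, C4a, C8a) at C4–C4a and O1–C2. The feature exploited is that C4a lies between the oxygen on C8a and the hydroxyl on C5, which is hydrogen-bonded to the C6 acyl group. Heating an aryl 1,1-dimethylpropargyl ether should forge C4–C4a, then re-close O1–C2, building the pyran in one operation at exactly that carbon. The precursor is 2'-hydroxy-6'-methoxyacetophenone carrying the propargyl ether on O4'. Afterwards, C8 is prenylated by para-Claisen–Cope rearrangement and the acetyl group is turned into the aryl 1,2-dione by α-arylation and aerobic oxidation.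

Key step: step 2

Remark on the structure: the target has no stereocentre. In chromene numbering it carries the hydroxyl on C5, the dione on C6, the methoxy group on C7 and the prenyl group on C8; the chromene made in step 2 already has the first three oxygen and acyl positions in place. Primed locants refer to the acetophenone ring before cyclisation.

Assumption: 1-bromo-4-(methoxymethoxy)benzene, the methoxymethyl ether of 4-bromophenol, is taken as a purchasable catalogue compound.

Step 1
Reactants: 1 2',4'-dihydroxy-6'-methoxyacetophenone; 2 3-chloro-3-methylbut-1-yne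
Product: 3 1-[2-hydroxy-6-methoxy-4-(2-methylbut-3-yn-2-yloxy)phenyl]ethanone
Conditions: CuCl2·2H2O (1 mol%), DBU (1.2 equiv), MeCN, 0 °C
Reagents that add atoms: 3-chloro-3-methylbut-1-yne (compound 2), CC(C)(Cl)C#C
Why: Copper-catalysed O-propargylation of a phenol with a tertiary propargylic chloride, in which a copper acetylide ionises to an allenylidene-type electrophile; the free 4'-hydroxyl is more acidic and far more nucleophilic than the hydrogen-bonded 2'-hydroxyl, so a slight excess of the chloride should alkylate O4' only.

Step 2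
Reactants: 3 1-[2-hydroxy-6-methoxy-4-(2-methylbut-3-yn-2-yloxy)phenyl]ethanone
Product: 7 1-(5-hydroxy-7-methoxy-2,2-dimethyl-2H-chromen-6-yl)ethanone, via allenyl dienone 4 (not isolated), via allenyl phenol 5 (not isolated), via vinyl quinone methide 6 (not isolated)
Conditions: N,N-diethylaniline, 190 °C, N2
Reagents that add atoms: none
Why: Aromatic propargyl Claisen rearrangement, the known thermal route from aryl 1,1-dimethylpropargyl ethers to 2,2-dimethyl-2H-chromenes: a [3,3] shift bonds the alkyne terminus to C3' (the C4–C4a bond) and gives allenyl dienone 4, which enolises to allenyl phenol 5. A 1,5-hydrogen shift from the 4'-hydroxyl to the central allene carbon then gives the Z-configured vinyl quinone methide 6. The pyran ring closes by thermal disrotatory oxa-6π electrocyclisation of this dienone, which re-forms the O1–C2 bond. No stereocentre remains in the product, so no stereocontrol is needed. The selectivity required is that between the two ortho carbons C3' and C5'. The hydrogen bond from the 2'-hydroxyl to the acetyl oxygen fixes double-bond character in C3'–C4', so the shift should go to C3', the carbon between the two oxygens, and the gem-dimethyl group speeds both pericyclic steps.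

Step 3
Reactants: 7 1-(5-hydroxy-7-methoxy-2,2-dimethyl-2H-chromen-6-yl)ethanone; 8 prenyl bromide (1-bromo-3-methylbut-2-ene)
Product: 9 1-[7-methoxy-2,2-dimethyl-5-(3-methylbut-2-enyloxy)-2H-chromen-6-yl]ethanone
Conditions: K2CO3, DMF, 60 °C
Reagents that add atoms: prenyl bromide (compound 8), CC(C)=CCBr
Why: Williamson ether synthesis: carbonate in a dipolar aprotic solvent should break the hydrogen bond of the C5 hydroxyl, the only site of 7 that carbonate deprotonates, and the phenoxide should displace bromide from the primary allylic halide at oxygen.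

Step 4
Reactants: 9 1-[7-methoxy-2,2-dimethyl-5-(3-methylbut-2-enyloxy)-2H-chromen-6-yl]ethanone
Product: 12 1-[5-hydroxy-7-methoxy-2,2-dimethyl-8-(3-methylbut-2-enyl)-2H-chromen-6-yl]ethanone, via ortho dienone 10 (not isolated), via para dienone 11 (not isolated)
Conditions: N,N-diethylaniline, 200 °C, N2, sealed tube
Reagents that add atoms: none
Why: Para-Claisen rearrangement (aromatic Claisen rearrangement followed by Cope rearrangement): both carbons ortho to the ether (C6 and C4a) are substituted, so ortho dienone 10 from the first [3,3] shift cannot enolise and should pass the allyl unit on by a second [3,3] shift to C8, the only ring carbon that bears hydrogen, where enolisation of para dienone 11 restores the chelated phenol; two allylic inversions return the unbranched prenyl group.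

Step 5
Reactants: 12 1-[5-hydroxy-7-methoxy-2,2-dimethyl-8-(3-methylbut-2-enyl)-2H-chromen-6-yl]ethanone
Product: 13 1-[7-methoxy-5-(methoxymethoxy)-2,2-dimethyl-8-(3-methylbut-2-enyl)-2H-chromen-6-yl]ethanone
Conditions: NaH (1.1 equiv), MOMCl, DMF, 0 °C to rt
Reagents that add atoms: chloromethyl methyl ether (MOMCl), COCCl
Why: Williamson-type protection of the phenol as its methoxymethyl ether via the sodium phenoxide, so that the strong base of step 6 and the oxygen of step 7 do not meet a free electron-rich phenoxide; one equivalent of hydride should leave the much less acidic methyl ketone untouched.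

Step 6
Reactants: 13 1-[7-methoxy-5-(methoxymethoxy)-2,2-dimethyl-8-(3-methylbut-2-enyl)-2H-chromen-6-yl]ethanone; 14 1-bromo-4-(methoxymethoxy)benzene
Product: 15 1-[7-methoxy-5-(methoxymethoxy)-2,2-dimethyl-8-(3-methylbut-2-enyl)-2H-chromen-6-yl]-2-[4-(methoxymethoxy)phenyl]ethanone
Conditions: Pd(OAc)2 (2 mol%), Xantphos (2.4 mol%), NaOtBu (2.2 equiv), toluene, 80 °C
Reagents that add atoms: 1-bromo-4-(methoxymethoxy)benzene (compound 14), COCOc1ccc(Br)cc1
Why: Palladium-catalysed α-arylation of a ketone enolate (Buchwald–Hartwig type): zerovalent palladium formed in the flask inserts into the C–Br bond of 14, the sodium enolate of the methyl ketone (its only enolisable position) replaces bromide on palladium, and reductive elimination forms the C–C bond, with the wide-bite-angle Xantphos favouring monoarylation and the trisubstituted and cyclic cis alkenes being poor Heck partners.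

Step 7
Reactants: 15 1-[7-methoxy-5-(methoxymethoxy)-2,2-dimethyl-8-(3-methylbut-2-enyl)-2H-chromen-6-yl]-2-[4-(methoxymethoxy)phenyl]ethanone
Product: 17 1-[7-methoxy-5-(methoxymethoxy)-2,2-dimethyl-8-(3-methylbut-2-enyl)-2H-chromen-6-yl]-2-[4-(methoxymethoxy)phenyl]ethane-1,2-dione, via α-hydroperoxy ketone 16 (not isolated)
Conditions: air (O2), DABCO (20 mol%), DMF, 90 °C
Reagents that add atoms: dioxygen, O=O
Why: Base-catalysed autoxidation of a deoxybenzoin to a benzil: DABCO enolises the doubly activated methylene, the enolate takes up dioxygen to give α-hydroperoxy ketone 16, and base-induced loss of water (Kornblum–DeLaMare-type fragmentation) should give the 1,2-dione, which has no enolisable position left and is not oxidised further.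

Step 8
Reactants: 17 1-[7-methoxy-5-(methoxymethoxy)-2,2-dimethyl-8-(3-methylbut-2-enyl)-2H-chromen-6-yl]-2-[4-(methoxymethoxy)phenyl]ethane-1,2-dione
Product: 18 1-[5-hydroxy-7-methoxy-2,2-dimethyl-8-(3-methylbut-2-enyl)-2H-chromen-6-yl]-2-(4-hydroxyphenyl)ethane-1,2-dione
Conditions: HCl (3 M aq.), MeOH, 40 °C
Reagents that add atoms: none
Why: Acid-catalysed acetal cleavage (transacetalisation to methanol) should remove both methoxymethyl groups, while the prenyl group has no free ortho hydroxyl to cyclise onto and the dione, the chromene and the aryl methyl ether are stable to dilute acid at this temperature.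

Compound list
1 | 2',4'-dihydroxy-6'-methoxyacetophenone, 1-(2,4-dihydroxy-6-methoxyphenyl)ethanone | CC(=O)c1c(O)cc(O)cc1OC | starting material
2 | 3-chloro-3-methylbut-1-yne | CC(C)(Cl)C#C | starting material
3 | 1-[2-hydroxy-6-methoxy-4-(2-methylbut-3-yn-2-yloxy)phenyl]ethanone | CC(=O)c1c(O)cc(OC(C)(C)C#C)cc1OC | intermediate
4 | allenyl dienone (not isolated, racemic): 4-acetyl-5-hydroxy-3-methoxy-6-(3-methylbuta-1,2-dienyl)cyclohexa-2,4-dien-1-one | CC(=O)C1=C(O)C(C=C=C(C)C)C(=O)C=C1OC | intermediate
5 | allenyl phenol (not isolated): 1-[2,4-dihydroxy-6-methoxy-3-(3-methylbuta-1,2-dienyl)phenyl]ethanone | CC(=O)c1c(O)c(C=C=C(C)C)c(O)cc1OC | intermediate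
6 | vinyl quinone methide (not isolated): (6Z)-4-acetyl-5-hydroxy-3-methoxy-6-(3-methylbut-2-enylidene)cyclohexa-2,4-dien-1-one | CC(=O)C1=C(O)/C(=C/C=C(C)C)C(=O)C=C1OC | intermediate
7 | 1-(5-hydroxy-7-methoxy-2,2-dimethyl-2H-chromen-6-yl)ethanone (6-acetyl-5-hydroxy-7-methoxy-2,2-dimethyl-2H-chromene) | COc1cc2OC(C)(C)C=Cc2c(O)c1C(C)=O | intermediate
8 | prenyl bromide, 1-bromo-3-methylbut-2-ene | CC(C)=CCBr | starting material
9 | 1-[7-methoxy-2,2-dimethyl-5-(3-methylbut-2-enyloxy)-2H-chromen-6-yl]ethanone | COc1cc2OC(C)(C)C=Cc2c(OCC=C(C)C)c1C(C)=O | intermediate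
10 | ortho dienone (not isolated, racemic): 6-acetyl-7-methoxy-2,2-dimethyl-6-(2-methylbut-3-en-2-yl)-2H-chromen-5(6H)-one | COC1=CC2=C(C=CC(C)(C)O2)C(=O)C1(C(C)=O)C(C)(C)C=C | intermediate
11 | para dienone (not isolated, racemic): 6-acetyl-7-methoxy-2,2-dimethyl-8-(3-methylbut-2-enyl)-2H-chromen-5(8H)-one | COC1=C(C(C)=O)C(=O)C2=C(OC(C)(C)C=C2)C1CC=C(C)C | intermediate
12 | 1-[5-hydroxy-7-methoxy-2,2-dimethyl-8-(3-methylbut-2-enyl)-2H-chromen-6-yl]ethanone | COc1c(CC=C(C)C)c2OC(C)(C)C=Cc2c(O)c1C(C)=O | intermediate
13 | 1-[7-methoxy-5-(methoxymethoxy)-2,2-dimethyl-8-(3-methylbut-2-enyl)-2H-chromen-6-yl]ethanone | COCOc1c(C(C)=O)c(OC)c(CC=C(C)C)c2OC(C)(C)C=Cc12 | intermediate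
14 | 1-bromo-4-(methoxymethoxy)benzene | COCOc1ccc(Br)cc1 | starting material
15 | 1-[7-methoxy-5-(methoxymethoxy)-2,2-dimethyl-8-(3-methylbut-2-enyl)-2H-chromen-6-yl]-2-[4-(methoxymethoxy)phenyl]ethanone | COCOc1ccc(CC(=O)c2c(OC)c(CC=C(C)C)c3OC(C)(C)C=Cc3c2OCOC)cc1 | intermediate
16 | α-hydroperoxy ketone (not isolated, racemic): 2-hydroperoxy-1-[7-methoxy-5-(methoxymethoxy)-2,2-dimethyl-8-(3-methylbut-2-enyl)-2H-chromen-6-yl]-2-[4-(methoxymethoxy)phenyl]ethanone | COCOc1ccc(C(OO)C(=O)c2c(OC)c(CC=C(C)C)c3OC(C)(C)C=Cc3c2OCOC)cc1 | intermediate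
17 | 1-[7-methoxy-5-(methoxymethoxy)-2,2-dimethyl-8-(3-methylbut-2-enyl)-2H-chromen-6-yl]-2-[4-(methoxymethoxy)phenyl]ethane-1,2-dione | COCOc1ccc(C(=O)C(=O)c2c(OC)c(CC=C(C)C)c3OC(C)(C)C=Cc3c2OCOC)cc1 | intermediate
18 | 1-[5-hydroxy-7-methoxy-2,2-dimethyl-8-(3-methylbut-2-enyl)-2H-chromen-6-yl]-2-(4-hydroxyphenyl)ethane-1,2-dione | COc1c(CC=C(C)C)c2c(c(O)c1C(=O)C(=O)c1ccc(O)cc1)C=CC(C)(C)O2 | target

Total step count: 8 steps.
Longest linear sequence: 8 steps (from 1 to 18).

Steps most likely to fail

Step 4 (para-Claisen–Cope). At about 200 °C the ortho dienone may fragment with loss of the allyl unit, returning the phenol, faster than it undergoes the Cope shift. If the first shift goes to the ring-fusion carbon, the allyl unit may also travel on toward C3 of the pyran instead of C8. The fallback sets out from 7 and comes back at 12, replacing steps 3 and 4. Electrophilic iodination of C8, the only arene carbon bearing hydrogen and para to the C5 hydroxyl, with N-iodosuccinimide in MeCN at 0 °C should give 1-(5-hydroxy-8-iodo-7-methoxy-2,2-dimethyl-2H-chromen-6-yl)ethanone F1. Stille coupling of this iodide with tributyl(3-methylbut-2-enyl)stannane (Pd(PPh3)4, DMF, 90 °C) should then transfer the prenyl group to C8 and give 12.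

Step 7 (aerobic oxidation). The α-hydroperoxide may cleave the central C–C bond instead of losing water, or radical chain autoxidation may start at the benzylic, allylic methylene of the prenyl group. The fallback sets out from 15 and comes back at 17. The potassium enolate of 15 (KN(SiMe3)2, THF, −78 °C) is hydroxylated with 2-(phenylsulfonyl)-3-phenyloxaziridine (Davis enolate oxidation). This should give racemic 2-hydroxy-1-[7-methoxy-5-(methoxymethoxy)-2,2-dimethyl-8-(3-methylbut-2-enyl)-2H-chromen-6-yl]-2-[4-(methoxymethoxy)phenyl]ethanone F2. Oxidation of this secondary alcohol with Dess–Martin periodinane (NaHCO3, CH2Cl2, rt) should give dione 17 without any contact between the alkenes and oxygen radicals.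

Step 2 (key step). Regiocontrol may be incomplete: part of the [3,3] shift may go to C5', the ortho carbon next to the methoxy group, and the cascade would then end in the linear isomeric chromene. The fallback sets out from 1 and comes back at 7, replacing steps 1 and 2. Compound 1 is condensed with 3-methylbut-2-enal (ethylenediammonium diacetate, xylene, 140 °C), so that the C–C bond is made by attack of the most nucleophilic ring carbon, C3' between the two hydroxyls, on the aldehyde. The adduct 1-[2,4-dihydroxy-3-(1-hydroxy-3-methylbut-2-enyl)-6-methoxyphenyl]ethanone F3 is not isolated. It should lose water to give quinone methide 6, which closes through the free 4'-oxygen to 7 as in step 2, while the 2'-hydroxyl stays tied up in its hydrogen bond.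

Further compounds
F1 | step 4 | 1-(5-hydroxy-8-iodo-7-methoxy-2,2-dimethyl-2H-chromen-6-yl)ethanone | COc1c(I)c2OC(C)(C)C=Cc2c(O)c1C(C)=O
F2 | step 7 | 2-hydroxy-1-[7-methoxy-5-(methoxymethoxy)-2,2-dimethyl-8-(3-methylbut-2-enyl)-2H-chromen-6-yl]-2-[4-(methoxymethoxy)phenyl]ethanone (racemic) | COCOc1ccc(C(O)C(=O)c2c(OC)c(CC=C(C)C)c3OC(C)(C)C=Cc3c2OCOC)cc1
F3 | step 2 | 1-[2,4-dihydroxy-3-(1-hydroxy-3-methylbut-2-enyl)-6-methoxyphenyl]ethanone (racemic, not isolated) | CC(=O)c1c(O)c(C(O)C=C(C)C)c(O)cc1OC
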